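**Retrosynthetic overview**
- Pakyonol comes from its ring C benzyl ether by hydrogenolysis. The benzyl ether comes from an open-chain ring C styrene carrying a ring B iodide, by closing the 20-membered ring at the C(ring B)–CH2 bond (9-BBN hydroboration, then intramolecular B-alkyl Suzuki coupling).
- The strategy rests on the CH2–CH2 bridge between ring B and ring C. Both rings are para-linked, so a stilbene at this position would be straight and stiff; the ring is therefore closed with the bridge already saturated.
- The styrene comes from the corresponding ring C aldehyde by methylenation. The aldehyde comes from SNAr of the ring D phenol on 3-(benzyloxy)-4-fluorobenzaldehyde (ring C–O–ring D ether).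
- The ring A–CH2CH2–ring D bibenzyl comes from a Wittig reaction between 3-(4-iodophenoxy)-4-methoxybenzaldehyde and the ylide of (3-hydroxybenzyl)triphenylphosphonium bromide, then diimide reduction. The ring A–O–ring B ether comes from Ullmann coupling of isovanillin with 1,4-diiodobenzene.
- All four benzene rings are bought; the only ring formed is the 20-membered macrocycle, in step 9.

Key step: step 9

Remark: the Wittig product 8 is carried on as an E/Z mixture, since both isomers should give the same bibenzyl 9.

**Route**

Step 1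
Reactants: 1 isovanillin (3-hydroxy-4-methoxybenzaldehyde); 2 1,4-diiodobenzene (4 equiv)
Product: 3 3-(4-iodophenoxy)-4-methoxybenzaldehyde
Conditions: CuI (10 mol%), N,N-dimethylglycine hydrochloride (30 mol%), Cs2CO3, dioxane, 90 °C
Reagents that add atoms: none
Why: Ligand-accelerated Ullmann O-arylation of a phenol with an aryl iodide; the excess of the symmetric diiodide should hold back a second arylation, and the non-enolisable aldehyde tolerates carbonate.

Step 2
Reactants: 4 3-hydroxybenzaldehyde
Product: 5 3-hydroxybenzyl alcohol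
Conditions: NaBH4, MeOH, 0 °C
Reagents that add atoms: none
Why: Borohydride reduction of an aromatic aldehyde to the benzylic alcohol, with the phenol untouched.

Step 3
Reactants: 5 3-hydroxybenzyl alcohol
Product: 6 (3-hydroxybenzyl)triphenylphosphonium bromide
Conditions: PPh3·HBr, MeCN, reflux
Reagents that add atoms: triphenylphosphine hydrobromide, Br.c1ccc(cc1)P(c1ccccc1)c1ccccc1
Why: Acid-promoted conversion of a benzylic alcohol into its phosphonium salt (benzylic substitution by bromide, then by the phosphine), a known reaction of hydroxybenzyl alcohols that leaves the phenol free.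

Step 4
Reactants: 6 (3-hydroxybenzyl)triphenylphosphonium bromide; 3 3-(4-iodophenoxy)-4-methoxybenzaldehyde
Product: 8 3-[2-[3-(4-iodophenoxy)-4-methoxyphenyl]ethenyl]phenol (E/Z mixture), via phenolate ylide 7 (not isolated)
Conditions: KOtBu (2.2 equiv), THF, 0 °C; then 3, 0 °C to rt; aq. NH4Cl
Reagents that add atoms: none
Why: Wittig olefination with the doubly deprotonated salt; the meta phenolate is not conjugated with the ylide carbon, so the ylide should stay reactive, and the alkoxide base avoids halogen–metal exchange at the aryl iodide.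

Step 5
Reactants: 8 3-[2-[3-(4-iodophenoxy)-4-methoxyphenyl]ethenyl]phenol (E/Z mixture)
Product: 9 3-[2-[3-(4-iodophenoxy)-4-methoxyphenyl]ethyl]phenol
Conditions: TsNHNH2 (excess, in portions), NaOAc, DME/H2O, reflux
Reagents that add atoms: none
Why: Diimide reduction (concerted syn transfer of two hydrogens to the C=C), which saturates the stilbene without touching the aryl iodide that catalytic hydrogenation over palladium would remove.

Step 6
Reactants: 10 4-fluoro-3-hydroxybenzaldehyde
Product: 11 3-(benzyloxy)-4-fluorobenzaldehyde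
Conditions: BnBr, K2CO3, acetone, reflux
Reagents that add atoms: benzyl bromide, BrCc1ccccc1
Why: Williamson etherification of the phenol, much faster than any self-SNAr of the phenolate at this temperature.

Step 7
Reactants: 9 3-[2-[3-(4-iodophenoxy)-4-methoxyphenyl]ethyl]phenol; 11 3-(benzyloxy)-4-fluorobenzaldehyde
Product: 12 3-(benzyloxy)-4-[3-[2-[3-(4-iodophenoxy)-4-methoxyphenyl]ethyl]phenoxy]benzaldehyde
Conditions: K2CO3, DMF, 110 °C
Reagents that add atoms: none
Why: Nucleophilic aromatic substitution (addition–elimination) of the ring D phenolate at the fluoride para to the formyl group; the unactivated ring B iodide does not take part.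

Step 8
Reactants: 12 3-(benzyloxy)-4-[3-[2-[3-(4-iodophenoxy)-4-methoxyphenyl]ethyl]phenoxy]benzaldehyde
Product: 13 2-(benzyloxy)-4-ethenyl-1-[3-[2-[3-(4-iodophenoxy)-4-methoxyphenyl]ethyl]phenoxy]benzene (open-chain ring C styrene with ring B iodide)
Conditions: Ph3PCH3Br, KOtBu, THF, 0 °C to rt
Reagents that add atoms: methyltriphenylphosphonium bromide, [Br-].C[P+](c1ccccc1)(c1ccccc1)c1ccccc1
Why: Wittig methylenation of an aromatic aldehyde with the non-stabilised ylide; ethers and the aryl iodide are inert.

Step 9
Reactants: 13 2-(benzyloxy)-4-ethenyl-1-[3-[2-[3-(4-iodophenoxy)-4-methoxyphenyl]ethyl]phenoxy]benzene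
Product: 15 O-benzylpakyonol (20-membered macrocycle), via alkyl-9-BBN borane 14 (not isolated)
Conditions: 9-BBN (0.5 M in THF, 1.5 equiv), 0 °C to rt; then syringe-pump addition over 12 h to PdCl2(dppf) (15 mol%), AsPh3 (15 mol%), Cs2CO3 (3 equiv), DMF/THF/H2O, 60 °C, about 1 mM final
Reagents that add atoms: none
Why: 9-BBN adds syn across the ring C vinyl group through a four-centre transition state with boron on the terminal carbon; zerovalent palladium formed from PdCl2(dppf) then inserts into the ring B C–I bond, the base-activated primary alkylborane transfers its alkyl group to divalent palladium, and reductive elimination makes the CH2–C(ring B) bond. The closest known reaction type is the intramolecular Suzuki–Miyaura coupling of a B-alkyl-9-BBN generated in the same flask from a terminal alkene, which has been used to close macrocycles. The 20-membered ring closes end to end through a 21-membered palladacycle that contracts on reductive elimination, and because the new bridge is a flexible CH2–CH2 unit the two para-linked rings never have to be held across a stiff alkene. No stereocentre is formed. The step needs terminal hydroboration, secured by the bulk of 9-BBN on a monosubstituted styrene, and ring closure faster than β-hydride elimination and intermolecular coupling, secured by the wide-bite-angle dppf ligand and slow addition at high dilution; the iodide is the only site that adds to palladium and nothing else in 13 reacts with the borane.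

Step 10
Reactants: 15 O-benzylpakyonol
Product: 16 pakyonol
Conditions: H2 (1 atm), 10% Pd/C, EtOAc/MeOH, rt
Reagents that add atoms: none
Why: Palladium-catalysed hydrogenolysis of the aryl benzyl ether; the methyl ether, the diaryl ethers and the bibenzyl bridges carry nothing else that is reduced.

**Compound list**

1 | isovanillin (3-hydroxy-4-methoxybenzaldehyde) | COc1ccc(C=O)cc1O | starting material
2 | 1,4-diiodobenzene | Ic1ccc(I)cc1 | starting material
3 | 3-(4-iodophenoxy)-4-methoxybenzaldehyde | COc1ccc(C=O)cc1Oc1ccc(I)cc1 | intermediate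
4 | 3-hydroxybenzaldehyde | O=Cc1cccc(O)c1 | starting material
5 | 3-hydroxybenzyl alcohol | OCc1cccc(O)c1 | intermediate
6 | (3-hydroxybenzyl)triphenylphosphonium bromide | [Br-].Oc1cccc(C[P+](c2ccccc2)(c2ccccc2)c2ccccc2)c1 | intermediate
7 | potassium 3-[(triphenylphosphoranylidene)methyl]phenolate (phenolate ylide, not isolated) | [K+].[O-]c1cccc(C=P(c2ccccc2)(c2ccccc2)c2ccccc2)c1 | intermediate
8 | 3-[2-[3-(4-iodophenoxy)-4-methoxyphenyl]ethenyl]phenol (E/Z mixture) | COc1ccc(C=Cc2cccc(O)c2)cc1Oc1ccc(I)cc1 | intermediate
9 | 3-[2-[3-(4-iodophenoxy)-4-methoxyphenyl]ethyl]phenol | COc1ccc(CCc2cccc(O)c2)cc1Oc1ccc(I)cc1 | intermediate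
10 | 4-fluoro-3-hydroxybenzaldehyde | O=Cc1ccc(F)c(O)c1 | starting material
11 | 3-(benzyloxy)-4-fluorobenzaldehyde | O=Cc1ccc(F)c(OCc2ccccc2)c1 | intermediate
12 | 3-(benzyloxy)-4-[3-[2-[3-(4-iodophenoxy)-4-methoxyphenyl]ethyl]phenoxy]benzaldehyde | COc1ccc(CCc2cccc(Oc3ccc(C=O)cc3OCc3ccccc3)c2)cc1Oc1ccc(I)cc1 | intermediate
13 | 2-(benzyloxy)-4-ethenyl-1-[3-[2-[3-(4-iodophenoxy)-4-methoxyphenyl]ethyl]phenoxy]benzene | COc1ccc(CCc2cccc(Oc3ccc(C=C)cc3OCc3ccccc3)c2)cc1Oc1ccc(I)cc1 | intermediate
14 | B-alkyl-9-BBN from terminal hydroboration of 13 (not isolated) | COc1ccc(CCc2cccc(Oc3ccc(CCB4C5CCCC4CCC5)cc3OCc3ccccc3)c2)cc1Oc1ccc(I)cc1 | intermediate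
15 | O-benzylpakyonol | COc1ccc2cc1Oc1ccc(cc1)CCc1ccc(c(OCc3ccccc3)c1)Oc1cccc(c1)CC2 | intermediate
16 | pakyonol | COc1ccc2cc1Oc1ccc(cc1)CCc1ccc(c(O)c1)Oc1cccc(c1)CC2 | target

**Step count**

Total: 10 steps. Longest linear sequence: 8 steps (steps 2, 3, 4, 5, 7, 8, 9, 10, from 3-hydroxybenzaldehyde).

**Steps most likely to fail**

1. Step 9. Intermolecular coupling to oligomers, β-hydride elimination from the alkylpalladium species and loss of boron by protonation may outrun closure of the 20-membered ring. The fallback sets out from aldehyde 12 and comes back at 15, closing the same bridge as a CH2–CH2 bond between two benzylic carbons. Reductive carbonylation of the ring B iodide (PdCl2(PPh3)2, CO, HCO2Na, DMF, 100 °C) should give the ring B/ring C dialdehyde F1. NaBH4 in MeOH/THF should reduce it to the bis(benzylic alcohol) F2, and PBr3 in CH2Cl2 at 0 °C should give the bis(benzylic bromide) F3. Intramolecular Wurtz coupling with sodium and tetraphenylethene in THF under high dilution, a known ring closure for macrocyclic bis(bibenzyls), should then give 15.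

2. Step 5. Diimide transfer to a 1,2-diaryl alkene is slow, so reduction may stay incomplete and leave stilbene that is hard to separate from the bibenzyl. The fallback sets out from isovanillin 1 and comes back at 12; it brings in the iodide only after the alkene is gone, so that ordinary catalytic hydrogenation can be used. MOMCl and iPr2NEt in CH2Cl2 should give 4-methoxy-3-(methoxymethoxy)benzaldehyde F4. Wittig reaction with ylide 7 should give the stilbene phenol F5 as an E/Z mixture, and H2 over Pd/C in EtOAc the bibenzyl phenol F6. SNAr with 11 (K2CO3, DMF, 110 °C) should give the MOM-protected diaryl ether aldehyde F7, and aqueous HCl in THF at 50 °C the free ring A phenol F8. Ullmann coupling of F8 with excess 2 (CuI, N,N-dimethylglycine hydrochloride, Cs2CO3, dioxane, 90 °C) gives 12.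

3. Step 4. The doubly deprotonated phosphonium salt may be poorly soluble and aggregated, so that olefination of 3 stalls. The fallback sets out from 3-hydroxybenzaldehyde 4 and comes back at 8 (as the E isomer); it replaces the phenolate ylide by a phosphonate carbanion with the phenol masked. TBSCl and imidazole in DMF should give 3-(tert-butyldimethylsilyloxy)benzaldehyde F9, NaBH4 the benzylic alcohol F10, and CBr4/PPh3 the benzylic bromide F11. Michaelis–Arbuzov reaction with P(OEt)3 at 130 °C should give the diethyl benzylphosphonate F12. Horner–Wadsworth–Emmons reaction with 3 (KOtBu, THF, 0 °C) should give the (E)-stilbene silyl ether F13, and TBAF in THF then frees the phenol to give 8.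

**Further compounds**

F1 | step 9 | 3-(benzyloxy)-4-[3-[2-[3-(4-formylphenoxy)-4-methoxyphenyl]ethyl]phenoxy]benzaldehyde | COc1ccc(CCc2cccc(Oc3ccc(C=O)cc3OCc3ccccc3)c2)cc1Oc1ccc(C=O)cc1
F2 | step 9 | [3-(benzyloxy)-4-[3-[2-[3-[4-(hydroxymethyl)phenoxy]-4-methoxyphenyl]ethyl]phenoxy]phenyl]methanol | COc1ccc(CCc2cccc(Oc3ccc(CO)cc3OCc3ccccc3)c2)cc1Oc1ccc(CO)cc1
F3 | step 9 | 2-(benzyloxy)-4-(bromomethyl)-1-[3-[2-[3-[4-(bromomethyl)phenoxy]-4-methoxyphenyl]ethyl]phenoxy]benzene | COc1ccc(CCc2cccc(Oc3ccc(CBr)cc3OCc3ccccc3)c2)cc1Oc1ccc(CBr)cc1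
F4 | step 5 | 4-methoxy-3-(methoxymethoxy)benzaldehyde | COCOc1cc(C=O)ccc1OC
F5 | step 5 | 3-[2-[4-methoxy-3-(methoxymethoxy)phenyl]ethenyl]phenol (E/Z mixture) | COCOc1cc(C=Cc2cccc(O)c2)ccc1OC
F6 | step 5 | 3-[2-[4-methoxy-3-(methoxymethoxy)phenyl]ethyl]phenol | COCOc1cc(CCc2cccc(O)c2)ccc1OC
F7 | step 5 | 3-(benzyloxy)-4-[3-[2-[4-methoxy-3-(methoxymethoxy)phenyl]ethyl]phenoxy]benzaldehyde | COCOc1cc(CCc2cccc(Oc3ccc(C=O)cc3OCc3ccccc3)c2)ccc1OC
F8 | step 5 | 3-(benzyloxy)-4-[3-[2-(3-hydroxy-4-methoxyphenyl)ethyl]phenoxy]benzaldehyde | COc1ccc(CCc2cccc(Oc3ccc(C=O)cc3OCc3ccccc3)c2)cc1O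
F9 | step 4 | 3-(tert-butyldimethylsilyloxy)benzaldehyde | CC(C)(C)[Si](C)(C)Oc1cccc(C=O)c1
F10 | step 4 | [3-(tert-butyldimethylsilyloxy)phenyl]methanol | CC(C)(C)[Si](C)(C)Oc1cccc(CO)c1
F11 | step 4 | [3-(bromomethyl)phenoxy](tert-butyl)dimethylsilane | CC(C)(C)[Si](C)(C)Oc1cccc(CBr)c1
F12 | step 4 | diethyl [3-(tert-butyldimethylsilyloxy)benzyl]phosphonate | CCOP(=O)(OCC)Cc1cccc(O[Si](C)(C)C(C)(C)C)c1
F13 | step 4 | (E)-tert-butyl[3-[2-[3-(4-iodophenoxy)-4-methoxyphenyl]ethenyl]phenoxy]dimethylsilane | COc1ccc(/C=C/c2cccc(O[Si](C)(C)C(C)(C)C)c2)cc1Oc1ccc(I)cc1
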